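**Plan**
1. Retrosynthesis: the angelate C–O bond, the C-11–O aryl ether bond and the C-4–C-13 bond are cut first. The remaining decalin is then cut twice across ring A, at the ring-fusion bond C-5–C-10 and at C-2–C-3, which unravels both rings into one acyclic chain.
2. Enabling feature: in ring A, C-10 and C-2 flank C-1, and C-5 and C-3 flank C-4. Ring A is therefore a 3+3 union of a methyl ketone (nucleophilic α and α′ carbons C-10 and C-2 around a temporary C-1 carbonyl) with an enoate (electrophilic β-carbon C-5 and carbonyl carbon C-3 around C-4). Because C-5–C-10 is shared with ring B, one base treatment closes ring B (Michael) and then ring A (Claisen).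
3. Forward order: geraniol supplies C-11, C-9, C-8, C-12, C-7, C-6 and C-5; an alkenyl Grignard adds C-10, C-15, C-1 and C-2 at C-9; metathesis adds C-4, C-14 and C-3. The keto enoate then gives ring B and ring A in one pot, O-1 is removed by carbonyl transposition, C-13 is added, and the angelate, the aryl ether and the C-3 alcohol follow.
4. Stereochemistry: C-8 comes from Sharpless epoxidation and C-9 from inversion in the epoxide opening. C-10 and C-5 are set in the key step under control of C-8 and C-9. C-4 is set by α-face hydroxymethylation anti to the C-10 methyl, and C-3 by axial hydride delivery.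

Key step: step 7

Remark: drimane numbering is used throughout (C-1 to C-10 ring carbons, C-11 = CH2O on C-9, C-12 = CH3 on C-8, C-13 = CH2O on C-4, C-14 = CH3 on C-4, C-15 = CH3 on C-10), and β is the face of the C-10 methyl. In this numbering the target is (3R,4S,5S,8S,9R,10R). Reagent 3 is taken as its E isomer; its olefin geometry is erased in step 5.

**Step 1**
Reactants: 1 geraniol
Product: 2 (2S,3S)-2,3-epoxygeraniol
Conditions: Ti(OiPr)4 (5 mol%), L-(+)-diethyl tartrate (6 mol%), t-BuOOH, 4 Å MS, CH2Cl2, −20 °C
Reagents that add atoms: tert-butyl hydroperoxide, CC(C)(C)OO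
Why: Sharpless asymmetric epoxidation of an allylic alcohol; with L-(+)-tartrate the oxygen should be delivered to the face that gives the (2S,3S)-epoxide, which fixes C-8 (S) and, after inversion in step 2, C-9.

**Step 2**
Reactants: 2 (2S,3S)-2,3-epoxygeraniol; 3 (E)-but-2-en-2-ylmagnesium bromide
Product: 4 (2R,3S)-2-[(2E)-but-2-en-2-yl]-3,7-dimethyloct-6-ene-1,3-diol
Conditions: 3 (3 equiv), CuBr·SMe2 (10 mol%), THF, −30 → 0 °C; aq NH4Cl
Reagents that add atoms: none
Why: Copper-catalysed SN2 opening of a 2,3-epoxy alcohol by an alkenyl Grignard reagent should occur at C-9, the epoxide carbon remote from the fully substituted C-8, with inversion, so C-9 becomes R while O-8 stays on the untouched tertiary centre.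

**Step 3**
Reactants: 4 the 1,3-diol; 5 di-tert-butylsilyl bis(trifluoromethanesulfonate)
Product: 6 (4S,5R)-5-[(2E)-but-2-en-2-yl]-2,2-di-tert-butyl-4-methyl-4-(4-methylpent-3-en-1-yl)-1,3,2-dioxasilinane
Conditions: 5 (1.1 equiv), 2,6-lutidine, CH2Cl2, 0 °C → rt
Reagents that add atoms: none
Why: Silylene protection of a 1,3-diol masks both hydroxyls in one step and ties O-8 to O-11 in a six-membered ring that later locks the ring-B chair; no stereocentre is touched.

**Step 4**
Reactants: 6 the silylene diene; 7 methyl methacrylate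
Product: 8 methyl (2E)-5-[(4S,5R)-5-[(2E)-but-2-en-2-yl]-2,2-di-tert-butyl-4-methyl-1,3,2-dioxasilinan-4-yl]-2-methylpent-2-enoate
Conditions: 7 (20 equiv), second-generation Hoveyda–Grubbs catalyst RuCl2(H2IMes)(=CH–C6H4-2-OiPr) (5 mol%), CH2Cl2, 40 °C
Reagents that add atoms: none
Why: Olefin cross-metathesis of the isopropylidene terminus with methyl methacrylate should replace CMe2 by C(Me)CO2Me with E geometry, while the hindered butenyl olefin next to C-9 is left alone; this brings in C-4, C-14 and C-3.

**Step 5**
Reactants: 8 the enoate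
Product: 10 methyl (2E)-5-[(4S,5R)-2,2-di-tert-butyl-5-(3-hydroxybutan-2-yl)-4-methyl-1,3,2-dioxasilinan-4-yl]-2-methylpent-2-enoate, via alkylborane 9 (not isolated)
Conditions: BH3·THF (1.2 equiv), THF, 0 °C → rt; then 30% H2O2, aq NaOAc, 0 °C → rt
Reagents that add atoms: hydrogen peroxide, OO
Why: Hydroboration–oxidation of the electron-rich trisubstituted olefin (boron to the less substituted C-1) should outpace reaction of borane with the deactivated enoate; the two new centres (C-10, C-1) form as a mixture that is erased in steps 6 and 7.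

**Step 6**
Reactants: 10 the secondary alcohol
Product: 11 methyl (2E)-5-[(4S,5R)-2,2-di-tert-butyl-4-methyl-5-(3-oxobutan-2-yl)-1,3,2-dioxasilinan-4-yl]-2-methylpent-2-enoate
Conditions: Dess–Martin periodinane, NaHCO3, CH2Cl2, rt
Reagents that add atoms: none
Why: Dess–Martin oxidation of a secondary alcohol gives the methyl ketone; the silylene and the enoate are inert, and the now epimerisable C-10 is enolised in step 7 anyway.

**Step 7**
Reactants: 11 the keto enoate
Product: 13 silylene-protected (4R,5R,8S,9R,10R)-4α,8β,10β-trimethyl-trans-decalin-1,3-dione carrying the 9β-CH2O–Si–O-8α bridge, via Michael adduct 12 (not isolated)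
Conditions: KOt-Bu (3 equiv), THF/t-BuOH (5:1), 0.01 M, 0 → 50 °C; then 1 M HCl
Reagents that add atoms: none
Why: KOt-Bu reversibly enolises the methyl ketone, the more substituted C-10 enolate adds to the enoate β-carbon C-5 (Michael, ring B), and after proton transfer the C-2 enolate of the same ketone is acylated by the ester carbon C-3 (Claisen, ring A), the 1,3-dione being deprotonated at once, which drives the sequence forward. The closest known reaction type is the consecutive Michael–Claisen synthesis of cyclohexane-1,3-diones from a methyl ketone and an α,β-unsaturated ester, here run intramolecularly. Ring B closes 6-exo-trig with the enolate double bond outside the new ring, and ring A closes 6-exo-trig at the ester carbonyl with the enolate double bond inside the new ring. C-10 and C-5 should be set by the C-8/C-9 pair: the trans-fused dioxasilinane fixes the ring-B chair (C-12 axial, O-8 and C-11 equatorial), A(1,3) strain puts H-9 in the enolate plane so that C-5 bonds on the face syn to C-8 with C-1 equatorial and C-15 axial, and the enoate arm sits equatorial, which makes H-5 axial and trans to C-15 (trans-decalin); C-4 should settle as the equatorial 4α-methyl epimer and is cleared in step 10. The step needs regioselectivity between the C-10 and C-2 enolates and between the two electrophilic carbons, which ring size secures (C-10 to C-5 and C-2 to C-3 are the only pairings that give six-membered rings, the others needing eight- or ten-membered rings), and high dilution keeps it intramolecular.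

**Step 8**
Reactants: 13 the 1,3-dione
Product: 14 (4R,5R,8S,9R,10R)-3-methoxy-2-en-1-one (vinylogous methyl ester of 13 at O-3)
Conditions: MeOH, HC(OMe)3, TsOH·H2O (5 mol%), rt
Reagents that add atoms: methanol, CO; trimethyl orthoformate, COC(OC)OC
Why: Acid-catalysed enol etherification of a cyclic 1,3-dione should take place at the less hindered carbonyl C-3, flanked by the tertiary C-4, and not at C-1, flanked by the quaternary C-10.

**Step 9**
Reactants: 14 the vinylogous ester
Product: 16 (4R,5R,8S,9R,10R)-4α-methyl-1-en-3-one, via allylic alcohol 15 (not isolated)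
Conditions: LiAlH4, Et2O, 0 °C; then 1 M HCl, THF, rt
Reagents that add atoms: water, O
Why: Stork–Danheiser carbonyl transposition: hydride reduces the vinylogous-ester carbonyl C-1, and acid hydrolysis of the enol ether with loss of the C-1 hydroxyl gives the 1-en-3-one, so the temporary C-1 oxygen leaves and C-3 keeps a carbonyl; C-4 equilibrates to the equatorial methyl epimer.

**Step 10**
Reactants: 16 the enone
Product: 18 (4S,5S,8S,9R,10R)-4α-hydroxymethyl-4β-methyl-1-en-3-one, via lithium dienolate 17 (not isolated)
Conditions: LiN(i-Pr)2 (1.2 equiv), THF, −78 °C; then CH2O (g), −78 °C; aq NH4Cl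
Reagents that add atoms: formaldehyde, C=O
Why: Kinetic α′-deprotonation of the enone (C-10 is quaternary, so C-4–H is the only acidic site) and aldol addition of the cross-conjugated enolate to formaldehyde; the electrophile should enter from the α face, anti to the axial C-10 methyl that shields the β face, which sets C-4 (S) with C-13 α and C-14 β.

**Step 11**
Reactants: 18 the hydroxymethyl enone
Product: 19 (4S,5S,8S,9R,10R)-4α-hydroxymethyl-4β-methyl-3-one (saturated ring A)
Conditions: H2 (1 atm), 10% Pd/C, EtOAc, rt
Reagents that add atoms: none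
Why: Heterogeneous catalytic hydrogenation of the disubstituted enone C=C; no stereocentre is created, and the silylene and the neopentyl hydroxyl are inert.

**Step 12**
Reactants: 19 the keto alcohol; 20 angelic acid
Product: 21 C-13 angelate of 19
Conditions: 20, 2,4,6-trichlorobenzoyl chloride, Et3N, toluene, rt; then 19, toluene, 80 °C
Reagents that add atoms: none
Why: Yamaguchi esterification through the mixed 2,4,6-trichlorobenzoic anhydride, run without a nucleophilic catalyst, should acylate with angelic acid without Z-to-E isomerisation; the primary C-13 hydroxyl is the only free hydroxyl.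

**Step 13**
Reactants: 21 the silylene angelate
Product: 22 8α,11-diol (3-oxo C-13 angelate)
Conditions: HF·pyridine, THF/pyridine, 0 °C → rt
Reagents that add atoms: none
Why: Fluoride cleavage of the dialkoxysilane (deprotection) under mildly acidic conditions frees O-8 and O-11 without touching the angelate or the ketone.

**Step 14**
Reactants: 22 the diol; 23 umbelliferone
Product: 24 C-11 umbelliferyl ether (3-oxo C-13 angelate, free 8α-OH)
Conditions: 23, PPh3, DIAD, THF, 0 °C → rt
Reagents that add atoms: none
Why: Mitsunobu etherification of the primary C-11 alcohol with the acidic phenol 23; the tertiary C-8 alcohol cannot be displaced, C-11 is not a stereocentre, and C-3 is still a ketone so no secondary alcohol competes.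

**Step 15**
Reactants: 24 the keto ether
Product: 25 CNP0139045.1
Conditions: NaBH4, CeCl3·7H2O, MeOH/THF, −40 °C
Reagents that add atoms: none
Why: Luche reduction should deliver hydride to the C-3 ketone in preference to the coumarin lactone and the angelate; axial attack from the α face (the β face is blocked by the axial C-14 and C-15 methyls) should give the equatorial 3β alcohol (3R).

**Compound list**
1 | geraniol, (2E)-3,7-dimethylocta-2,6-dien-1-ol | CC(C)=CCC/C(C)=C/CO | starting material
2 | (2S,3S)-2,3-epoxygeraniol | OC[C@@H]1O[C@@]1(C)CCC=C(C)C | intermediate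
3 | (E)-but-2-en-2-ylmagnesium bromide (THF solution) | C/C=C(\C)[Mg]Br | starting material
4 | (2R,3S)-2-[(2E)-but-2-en-2-yl]-3,7-dimethyloct-6-ene-1,3-diol | CC(C)=CCC[C@](C)(O)[C@@H](CO)/C(C)=C/C | intermediate
5 | di-tert-butylsilyl bis(trifluoromethanesulfonate) | CC(C)(C)[Si](OS(=O)(=O)C(F)(F)F)(OS(=O)(=O)C(F)(F)F)C(C)(C)C | starting material
6 | (4S,5R)-5-[(2E)-but-2-en-2-yl]-2,2-di-tert-butyl-4-methyl-4-(4-methylpent-3-en-1-yl)-1,3,2-dioxasilinane | CC(C)=CCC[C@]1(C)O[Si](C(C)(C)C)(C(C)(C)C)OC[C@H]1/C(C)=C/C | intermediate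
7 | methyl methacrylate | C=C(C)C(=O)OC | starting material
8 | methyl (2E)-5-[(4S,5R)-5-[(2E)-but-2-en-2-yl]-2,2-di-tert-butyl-4-methyl-1,3,2-dioxasilinan-4-yl]-2-methylpent-2-enoate | COC(=O)/C(C)=C/CC[C@]1(C)O[Si](C(C)(C)C)(C(C)(C)C)OC[C@H]1/C(C)=C/C | intermediate
9 | alkylborane from 8, boron on C-1 (3-boranylbutan-2-yl side chain; mixture of syn-addition diastereomers) | COC(=O)/C(C)=C/CC[C@]1(C)O[Si](C(C)(C)C)(C(C)(C)C)OC[C@H]1C(C)C(C)B | intermediate
10 | methyl (2E)-5-[(4S,5R)-2,2-di-tert-butyl-5-(3-hydroxybutan-2-yl)-4-methyl-1,3,2-dioxasilinan-4-yl]-2-methylpent-2-enoate (diastereomer mixture at C-10/C-1) | COC(=O)/C(C)=C/CC[C@]1(C)O[Si](C(C)(C)C)(C(C)(C)C)OC[C@H]1C(C)C(C)O | intermediate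
11 | methyl (2E)-5-[(4S,5R)-2,2-di-tert-butyl-4-methyl-5-(3-oxobutan-2-yl)-1,3,2-dioxasilinan-4-yl]-2-methylpent-2-enoate (C-10 epimers) | COC(=O)/C(C)=C/CC[C@]1(C)O[Si](C(C)(C)C)(C(C)(C)C)OC[C@H]1C(C)C(C)=O | intermediate
12 | Michael adduct, (5R,8S,9R,10R): ring B closed, C-10 bearing acetyl and methyl, C-5 bearing the CH(CH3)CO2Me arm (C-4 epimers), trans-fused to the dioxasilinane | COC(=O)C(C)[C@H]1CC[C@]2(C)O[Si](C(C)(C)C)(C(C)(C)C)OC[C@H]2[C@]1(C)C(C)=O | intermediate
13 | (4R,5R,8S,9R,10R)-4α,8β,10β-trimethyl-trans-decalin-1,3-dione with 9β-CH2O and 8α-O bridged by Si(t-Bu)2 (largely enolised) | C[C@@H]1[C@H]2CC[C@]3(C)O[Si](C(C)(C)C)(C(C)(C)C)OC[C@H]3[C@]2(C)C(=O)CC1=O | intermediate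
14 | (4R,5R,8S,9R,10R)-3-methoxy-2-en-1-one (vinylogous ester of 13) | C[C@@H]1[C@H]2CC[C@]3(C)O[Si](C(C)(C)C)(C(C)(C)C)OC[C@H]3[C@]2(C)C(=O)C=C1OC | intermediate
15 | 3-methoxy-2-en-1-ol from 14 (C-1 epimers) | C[C@@H]1[C@H]2CC[C@]3(C)O[Si](C(C)(C)C)(C(C)(C)C)OC[C@H]3[C@]2(C)C(O)C=C1OC | intermediate
16 | (4R,5R,8S,9R,10R)-4α-methyl-1-en-3-one | C[C@@H]1[C@H]2CC[C@]3(C)O[Si](C(C)(C)C)(C(C)(C)C)OC[C@H]3[C@]2(C)C=CC1=O | intermediate
17 | lithium 1,3-dien-3-olate of 16 | CC=1[C@H]2CC[C@]3(C)O[Si](C(C)(C)C)(C(C)(C)C)OC[C@H]3[C@]2(C)C=CC=1O[Li] | intermediate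
18 | (4S,5S,8S,9R,10R)-4α-hydroxymethyl-4β-methyl-1-en-3-one | OC[C@]1(C)[C@H]2CC[C@]3(C)O[Si](C(C)(C)C)(C(C)(C)C)OC[C@H]3[C@]2(C)C=CC1=O | intermediate
19 | (4S,5S,8S,9R,10R)-4α-hydroxymethyl-4β-methyl-3-one | OC[C@]1(C)[C@H]2CC[C@]3(C)O[Si](C(C)(C)C)(C(C)(C)C)OC[C@H]3[C@]2(C)CCC1=O | intermediate
20 | angelic acid, (2Z)-2-methylbut-2-enoic acid | C/C=C(/C)C(=O)O | starting material
21 | (4S,5S,8S,9R,10R) C-13 angelate of 19, silylene intact | C/C=C(/C)C(=O)OC[C@]1(C)[C@H]2CC[C@]3(C)O[Si](C(C)(C)C)(C(C)(C)C)OC[C@H]3[C@]2(C)CCC1=O | intermediate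
22 | (4S,5S,8S,9R,10R)-8α,11-dihydroxy-3-oxo C-13 angelate | C/C=C(/C)C(=O)OC[C@]1(C)[C@H]2CC[C@](C)(O)[C@@H](CO)[C@]2(C)CCC1=O | intermediate
23 | umbelliferone, 7-hydroxy-2H-chromen-2-one | Oc1ccc2ccc(=O)oc2c1 | starting material
24 | (4S,5S,8S,9R,10R)-8α-hydroxy-3-oxo-11-(2-oxo-2H-chromen-7-yloxy) C-13 angelate | C/C=C(/C)C(=O)OC[C@]1(C)[C@H]2CC[C@](C)(O)[C@@H](COc3ccc4ccc(=O)oc4c3)[C@]2(C)CCC1=O | intermediate
25 | CNP0139045.1, (3R,4S,5S,8S,9R,10R)-3β,8α-dihydroxy-11-(2-oxo-2H-chromen-7-yloxy) C-13 angelate | C/C=C(/C)C(=O)OC[C@]1(C)[C@H]2CC[C@](C)(O)[C@@H](COc3ccc4ccc(=O)oc4c3)[C@]2(C)CC[C@H]1O | target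

**Totals and risks**
Total step count: 15. Longest linear sequence: 15 steps (from geraniol 1).

The three steps most likely to fail:

Step 7. The risk is loss of diastereocontrol at C-10 and C-5 if the ring-B Michael closure reverses before the Claisen closure, or stalling at the Michael stage. The fallback sets out from 11 and comes back at 13, and makes the two bonds in separate, kinetically controlled operations. Ketone 11 is converted with Me3SiCl, NaI and Et3N in MeCN into the more substituted trimethylsilyl enol ether F1. TiCl4 in CH2Cl2 at −78 °C then closes C-5–C-10 by an irreversible intramolecular Mukaiyama–Michael addition, giving keto ester 12, which is now isolated. KN(SiMe3)2 in THF closes C-2–C-3 by Claisen condensation to give 13.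

Step 8. The risk is etherification at the wrong carbonyl oxygen (O-1 in place of O-3), which would turn the transposition of step 9 the wrong way. The fallback sets out from 13 and comes back at 19, and uses the other regioisomer productively. The 1-methoxy-1-en-3-one F2 is deprotonated at C-4 with LiN(i-Pr)2 and treated with formaldehyde (α′-alkylation of a vinylogous ester, again from the α face) to give the hydroxymethylated vinylogous ester F3. Li in NH3/THF with t-BuOH then reduces the β-methoxy enone with loss of methoxide and saturation of C-1–C-2, giving 19 directly.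

Step 14. The risk is slow SN2 displacement at the doubly β-branched C-11 oxyphosphonium ion, with competing oxetane formation by O-8 or elimination. The fallback sets out from 22 and comes back at 24, and makes the ether bond at the aryl carbon instead. It is a palladium-catalysed C–O coupling of the primary alcohol of 22 with commercial 7-bromocoumarin (O=c1ccc2ccc(Br)cc2o1) using Pd2(dba)3, RockPhos and Cs2CO3 in toluene at 90 °C. No new compound is made on the way (F0).

**Further compounds**
F1 | step 7 | methyl (2E)-5-[(4S,5R)-2,2-di-tert-butyl-4-methyl-5-[3-(trimethylsilyloxy)but-2-en-2-yl]-1,3,2-dioxasilinan-4-yl]-2-methylpent-2-enoate | COC(=O)/C(C)=C/CC[C@]1(C)O[Si](C(C)(C)C)(C(C)(C)C)OC[C@H]1C(C)=C(C)O[Si](C)(C)C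
F2 | step 8 | (4R,5R,8S,9R,10R)-1-methoxy-4α-methyl-1-en-3-one (regioisomer of 14) | C[C@@H]1[C@H]2CC[C@]3(C)O[Si](C(C)(C)C)(C(C)(C)C)OC[C@H]3[C@]2(C)C(OC)=CC1=O
F3 | step 8 | (4S,5S,8S,9R,10R)-4α-hydroxymethyl-1-methoxy-4β-methyl-1-en-3-one | OC[C@]1(C)[C@H]2CC[C@]3(C)O[Si](C(C)(C)C)(C(C)(C)C)OC[C@H]3[C@]2(C)C(OC)=CC1=O
F0 | step 14 | none | none
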